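Ring A is disconnected first, into vinylene carbonate and a monocyclic ring B precursor: C3–C4 and C1–C2 form in one radical [4+2] annulation, and the cis-2,3-glycol arrives as a temporary cyclic carbonate.
What makes this possible: in ring A the C2–C3 cis-glycol is a two-carbon enediol unit lying between the gem-dimethyl carbon C4 (a tertiary radical from an isopropenyl group on C5) and the C1 methylene on quaternary C10 (a formyl group used as a traceless sulfonylhydrazone radical acceptor).
The ring B precursor is cut back to (R)-carvone (C5 stereocentre; isopropenyl = C4, methyl = C17, C=O = C9); C10 is made quaternary by two formaldehyde aldol reactions anti to the isopropenyl group (C20 first, C1 second).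
Ring B is elaborated after the annulation: a C5 organolithium from (R)-linalool (C11–C16, C13 stereocentre) adds to the C9 ketone, and oxidative 1,3-transposition plus enone reduction set 9α-H; a Δ7-ene, its 7α,8α-epoxide and epoxide-to-allylic-alcohol isomerisation give 7α-OH/8(17)-ene; C20 acetylation and C2 angeloylation come last.
Order of ring formation: ring B from the chiral pool, then ring A in the key step; no other ring is formed.

Key step: step 5

Remark: labdane numbering is used for all intermediates (carvone C1, C2, C3, C4, C5, C6 = C9, C8, C7, C6, C5, C10; isopropenyl carbon = C4); α is the face of H5, β the face of C20; TBS = tert-butyldimethylsilyl.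

Step 1
Reactants: 1 (R)-(−)-carvone
Product: 3 trans-10-(TBS-oxymethyl)carvone, via lithium aldolate 2 (not isolated)
Conditions: LiN(i-Pr)2, THF, −78 °C; CH2O (gas, from paraformaldehyde), −78 °C; then t-BuMe2SiCl, DMPU, −78 → 0 °C
Reagents that add atoms: formaldehyde C=O; tert-butyldimethylsilyl chloride CC(C)(C)[Si](C)(C)Cl
Why: kinetic α′-deprotonation gives the cross-conjugated C10 enolate, whose aldol reaction with formaldehyde occurs anti to the isopropenyl group (this centre is re-enolised in step 2), and in-flask O-silylation of the aldolate prevents retro-aldol reaction and dehydration.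

Step 2
Reactants: 3 trans-10-(TBS-oxymethyl)carvone
Product: 4 10-(hydroxymethyl)-10-(TBS-oxymethyl)carvone (CH2OH trans, CH2OTBS cis to isopropenyl)
Conditions: LiN(i-Pr)2, THF, −78 °C; CH2O (gas), −78 °C; AcOH, −78 °C
Reagents that add atoms: formaldehyde C=O
Why: a second kinetic enolisation at C10 and aldol addition to formaldehyde, in which the electrophile again enters anti to the C5 isopropenyl group as in enolate alkylations of 6-substituted carvones, should place the new CH2OH (future C1) trans and the CH2OTBS (C20) cis to C4 and so fix the quaternary C10 centre.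

Step 3
Reactants: 4 10-(hydroxymethyl)-10-(TBS-oxymethyl)carvone
Product: 5 10-formyl-10-(TBS-oxymethyl)carvone
Conditions: Dess–Martin periodinane, CH2Cl2, 0 °C → rt
Reagents that add atoms: none
Why: Dess–Martin oxidation of the neopentyl primary alcohol under near-neutral conditions should give the non-enolisable β-keto aldehyde without retro-aldol or deformylation.

Step 4
Reactants: 5 10-formyl-10-(TBS-oxymethyl)carvone
Product: 6 (E)-N-tosylhydrazone of 5
Conditions: TsNHNH2, MeOH, 0 °C → rt
Reagents that add atoms: p-toluenesulfonyl hydrazide Cc1ccc(cc1)S(=O)(=O)NN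
Why: hydrazone condensation is chemoselective for the aldehyde over the hindered conjugated C9 ketone and installs the traceless radical acceptor at C1.

Step 5
Reactants: 6 (E)-N-tosylhydrazone; 7 vinylene carbonate
Product: 11 2α,3α-diol enone (ring A closed), via hydrazide carbonate 8 (not isolated), via hydrazide diol 9 (not isolated), via diazene diol 10 (not isolated)
Conditions: Fe(acac)3 (0.5 equiv), PhSiH3 (3 equiv, slow addition), 7 (20 equiv), EtOH/THF, 40 °C; then K2CO3, MeOH, rt → 65 °C
Reagents that add atoms: none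
Why: Proposed new method: iron-hydride hydrogen-atom transfer to the isopropenyl group should give the tertiary C4 radical, which adds to vinylene carbonate (C3–C4), and the nucleophilic dioxolanonyl radical at C2 then closes ring A by 6-exo-trig addition to the sulfonylhydrazone carbon (C1–C2); reduction of the hydrazinyl radical gives 8, methanolysis frees the glycol, and base-induced loss of sulfinate and N2 leaves C1 as CH2. The closest known reaction types are the HAT-initiated radical–polar crossover annulation of γ,δ-unsaturated aldehydes with enones (same two bond positions of a cyclohexane) and the HAT hydromethylation of olefins with formaldehyde sulfonylhydrazones (same traceless acceptor), while radical addition to vinylene carbonate and 6-exo cyclisation onto C=N are each known separately. Ring A closes through a chair in which the preset C5 and C10 centres keep C4 and C1 equatorial on ring B, which gives the trans ring fusion. The C2/C3 cis relationship is enforced by the five-membered carbonate, and the α orientation by the cyclisation: only the adduct radical with 3α-O can place O2 equatorial, whereas the 3β epimer would need O2 axial and syn-diaxial to both C20 and the 4β-methyl, so it should be reduced without ring closure and be removed by chromatography; the first addition itself is not expected to show a facial bias, so that share of material is lost. The step needs the C4 radical to add to vinylene carbonate (large excess, slow silane addition) faster than it is reduced, and the C2 radical to choose C1=N over the enone carbon C7, which is secured because attack at C7 would require the bulky C4 substituent axial on ring B.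

Step 6
Reactants: 11 2α,3α-diol enone
Product: 12 2α,3α-acetonide enone
Conditions: 2,2-dimethoxypropane, PPTS (cat.), CH2Cl2, rt
Reagents that add atoms: 2,2-dimethoxypropane COC(C)(C)OC
Why: acid-catalysed transacetalisation of the cis (axial/equatorial) glycol gives the isopropylidene acetal that protects ring A through the organometallic, chromium and dissolving-metal steps.

Step 7
Reactants: 13 (R)-(−)-linalool
Product: 14 (R)-linalool TBS ether
Conditions: t-BuMe2SiOTf, 2,6-lutidine, CH2Cl2, 0 °C
Reagents that add atoms: tert-butyldimethylsilyl triflate CC(C)(C)[Si](C)(C)OS(=O)(=O)C(F)(F)F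
Why: the silyl triflate silylates the tertiary allylic alcohol without ionisation, and the C13 stereocentre comes unchanged from the chiral pool.

Step 8
Reactants: 14 (R)-linalool TBS ether
Product: 16 (R)-4-methyl-4-(TBS-oxy)hex-5-enoic acid, via aldehyde 15 (not isolated)
Conditions: O3, CH2Cl2, −78 °C (Sudan Red 7B end point); Me2S; then NaClO2, NaH2PO4, 2-methyl-2-butene, t-BuOH/H2O, rt
Reagents that add atoms: ozone [O-][O+]=O; sodium chlorite [Na+].[O-]Cl=O
Why: ozonolysis is selective for the electron-rich trisubstituted alkene over the vinyl group deactivated by the allylic silyloxy substituent, and Pinnick oxidation converts the aldehyde to the acid.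

Step 9
Reactants: 16 (R)-4-methyl-4-(TBS-oxy)hex-5-enoic acid
Product: 18 (R)-5-iodo-3-methyl-3-(TBS-oxy)pent-1-ene, via Barton ester 17 (not isolated)
Conditions: N-hydroxypyridine-2-thione, DCC, DMAP (cat.), CH2Cl2, 0 °C, dark; then CHI3, hν (tungsten lamp), rt
Reagents that add atoms: iodoform IC(I)I
Why: Barton decarboxylative iodination removes the extra carbon through a primary radical that has no favourable cyclisation onto the vinyl group (only 4-exo or 5-endo modes) and is trapped by iodine-atom transfer from iodoform.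

Step 10
Reactants: 18 (R)-5-iodo-3-methyl-3-(TBS-oxy)pent-1-ene; 12 2α,3α-acetonide enone
Product: 20 C9 tertiary allylic alcohol (9β-OH, 9α side chain, Δ7), via organolithium 19 (not isolated)
Conditions: 18, t-BuLi (2.1 equiv), Et2O/pentane, −78 °C; CeCl3, THF, −78 °C; then 12, −78 → −40 °C; H2O
Reagents that add atoms: none
Why: iodine–lithium exchange and transmetalation to the organocerium reagent allow 1,2-addition to the hindered enone, which has no α-hydrogen at C10, without γ-deprotonation, from the α face anti to C20 (the C9 carbinol configuration is erased in step 11).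

Step 11
Reactants: 20 C9 tertiary allylic alcohol
Product: 21 7-oxo-Δ8(9) enone
Conditions: C5H5NH[CrO3Cl] (pyridinium chlorochromate, 3 equiv), 4 Å molecular sieves, CH2Cl2, rt
Reagents that add atoms: pyridinium chlorochromate [O-][Cr](=O)(=O)Cl.c1cc[nH+]cc1
Why: Babler–Dauben oxidative 1,3-transposition (chromate ester, [3,3] shift, oxidation) moves oxygen from C9 to C7 and gives the tetrasubstituted enone that carries the side chain on C9.

Step 12
Reactants: 21 7-oxo-Δ8(9) enone
Product: 23 Δ7-enol triflate (9α-H), via lithium enolate 22 (not isolated)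
Conditions: Li (2.3 equiv), NH3 (l)/THF, t-BuOH (1 equiv), −78 °C; isoprene; NH3 evaporated; PhN(SO2CF3)2, THF, 0 °C
Reagents that add atoms: N-phenylbis(trifluoromethanesulfonimide) O=S(=O)(N(c1ccccc1)S(=O)(=O)C(F)(F)F)C(F)(F)F
Why: dissolving-metal enone reduction protonates the β-carbon C9 axially from the α face (anti to the axial C20 group, giving the equatorial β side chain), and O-triflation traps the regiodefined C7 enolate.

Step 13
Reactants: 23 Δ7-enol triflate
Product: 24 Δ7-ene (labda-7,14-diene core)
Conditions: Pd(OAc)2 (5 mol%), PPh3, n-Bu3N, HCO2H, DMF, 60 °C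
Reagents that add atoms: none
Why: palladium-catalysed formate reduction of the enol triflate (oxidative addition to zerovalent palladium, formate decarboxylation, reductive elimination) gives the C7=C8 alkene regiospecifically without touching the vinyl group.

Step 14
Reactants: 24 Δ7-ene
Product: 25 7α,8α-epoxide
Conditions: dimethyldioxirane, acetone, −20 °C
Reagents that add atoms: dimethyldioxirane CC1(C)OO1
Why: neutral epoxidation is selective for the only electron-rich trisubstituted alkene and occurs from the α face because the axial C20 CH2OTBS group shields the β face of C8.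

Step 15
Reactants: 25 7α,8α-epoxide
Product: 26 7α-hydroxy-8(17)-ene
Conditions: 2,2,6,6-tetramethylpiperidine, n-BuLi, then Et2AlCl, toluene, 0 °C (gives diethylaluminium 2,2,6,6-tetramethylpiperidide); 25, 0 °C → rt; H2O
Reagents that add atoms: none
Why: the bulky aluminium amide (Yamamoto epoxide-to-allylic-alcohol isomerisation) removes a proton from the least hindered β-carbon, the C17 methyl, and opens the C8–O bond, so the exocyclic alkene forms and the oxygen stays α on C7.

Step 16
Reactants: 26 7α-hydroxy-8(17)-ene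
Product: 27 7-O-TBS ether
Conditions: t-BuMe2SiOTf, 2,6-lutidine, CH2Cl2, −78 → 0 °C
Reagents that add atoms: tert-butyldimethylsilyl triflate CC(C)(C)[Si](C)(C)OS(=O)(=O)C(F)(F)F
Why: silylation of the axial allylic 7α-hydroxyl removes it as a competitor for the two acylations that follow.

Step 17
Reactants: 27 7-O-TBS ether
Product: 28 C20 primary alcohol
Conditions: HF·pyridine, pyridine, THF, 0 °C
Reagents that add atoms: none
Why: buffered HF·pyridine cleaves the primary silyl ether much faster than the hindered secondary (C7) and tertiary (C13) silyl ethers and leaves the acetonide intact.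

Step 18
Reactants: 28 C20 primary alcohol
Product: 29 C20 acetate
Conditions: Ac2O, pyridine, DMAP (cat.), CH2Cl2, rt
Reagents that add atoms: acetic anhydride CC(=O)OC(C)=O
Why: DMAP-catalysed acetylation of the only free hydroxyl installs the C20 acetate.

Step 19
Reactants: 29 C20 acetate
Product: 30 2α,3α-diol
Conditions: PPTS, MeOH, 40 °C
Reagents that add atoms: none
Why: mild acid-catalysed transacetalisation removes the isopropylidene group, while the secondary and tertiary TBS ethers and the neopentyl acetate are stable to PPTS in methanol.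

Step 20
Reactants: 30 2α,3α-diol
Product: 31 2-O-angelate
Conditions: angelic acid, 2,4,6-trichlorobenzoyl chloride, Et3N, toluene, rt; then 30, toluene, 75 °C (no DMAP)
Reagents that add atoms: angelic acid C/C=C(/C)C(=O)O
Why: Yamaguchi-type mixed-anhydride esterification without a nucleophilic catalyst transfers the (Z)-acyl group without isomerisation to the tiglate and selects the equatorial 2α-OH over the axial 3α-OH flanked by the gem-dimethyl group.

Step 21
Reactants: 31 2-O-angelate
Product: 32 target, (13R)-20-acetoxy-2α-angeloyloxy-labda-8(17),14-diene-3α,7α,13-triol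
Conditions: HF·pyridine (excess), pyridine, THF, 0 → 40 °C
Reagents that add atoms: none
Why: fluoride-mediated desilylation under mildly acidic buffered conditions frees the 7α and 13 hydroxyls without acyl migration or ester cleavage.

Compound list
1 | (R)-(−)-carvone | CC(=C)[C@@H]1CC=C(C)C(=O)C1 | starting material
2 | lithium aldolate of trans-10-(hydroxymethyl)carvone | [Li+].O=C1C(C)=CC[C@@H](C(C)=C)[C@@H]1C[O-] | intermediate
3 | trans-10-(TBS-oxymethyl)carvone (CH2OTBS trans to isopropenyl) | O=C1C(C)=CC[C@@H](C(C)=C)[C@@H]1CO[Si](C)(C)C(C)(C)C | intermediate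
4 | 10-(hydroxymethyl)-10-(TBS-oxymethyl)carvone (CH2OH = C1 trans, CH2OTBS = C20 cis to isopropenyl) | O=C1C(C)=CC[C@@H](C(C)=C)[C@@]1(CO)CO[Si](C)(C)C(C)(C)C | intermediate
5 | 10-formyl-10-(TBS-oxymethyl)carvone | O=C1C(C)=CC[C@@H](C(C)=C)[C@@]1(C=O)CO[Si](C)(C)C(C)(C)C | intermediate
6 | (E)-N-tosylhydrazone of 5 | O=C1C(C)=CC[C@@H](C(C)=C)[C@@]1(/C=N/NS(=O)(=O)c2ccc(C)cc2)CO[Si](C)(C)C(C)(C)C | intermediate
7 | vinylene carbonate (1,3-dioxol-2-one) | O=C1OC=CO1 | starting material
8 | hydrazide carbonate: trans-decalin, 1β-(N′-tosylhydrazino), 2α,3α-cyclic carbonate, 4,4-dimethyl, Δ7-9-one, 20-OTBS | O=C1C(C)=CC[C@H]2C(C)(C)[C@@H]3OC(=O)O[C@@H]3[C@@H](NNS(=O)(=O)c4ccc(C)cc4)[C@]12CO[Si](C)(C)C(C)(C)C | intermediate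
9 | hydrazide diol: as 8 with free 2α,3α-diol | O=C1C(C)=CC[C@H]2C(C)(C)[C@H](O)[C@H](O)[C@@H](NNS(=O)(=O)c3ccc(C)cc3)[C@]12CO[Si](C)(C)C(C)(C)C | intermediate
10 | diazene diol: 1β-diazenyl 2α,3α-diol | O=C1C(C)=CC[C@H]2C(C)(C)[C@H](O)[C@H](O)[C@@H](N=N)[C@]12CO[Si](C)(C)C(C)(C)C | intermediate
11 | 2α,3α-diol enone: trans-decalin (5α-H, 10β-CH2OTBS), 4,4-dimethyl, 8-methyl, Δ7, C9 ketone | O=C1C(C)=CC[C@H]2C(C)(C)[C@H](O)[C@H](O)C[C@]12CO[Si](C)(C)C(C)(C)C | intermediate
12 | 2α,3α-acetonide of 11 | O=C1C(C)=CC[C@H]2C(C)(C)[C@@H]3OC(C)(C)O[C@@H]3C[C@]12CO[Si](C)(C)C(C)(C)C | intermediate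
13 | (R)-(−)-linalool | C=C[C@](C)(O)CCC=C(C)C | starting material
14 | (R)-linalool TBS ether | C=C[C@](C)(O[Si](C)(C)C(C)(C)C)CCC=C(C)C | intermediate
15 | (R)-4-methyl-4-(TBS-oxy)hex-5-enal | C=C[C@](C)(O[Si](C)(C)C(C)(C)C)CCC=O | intermediate
16 | (R)-4-methyl-4-(TBS-oxy)hex-5-enoic acid | C=C[C@](C)(O[Si](C)(C)C(C)(C)C)CCC(=O)O | intermediate
17 | Barton ester of 16 (N-acyloxypyridine-2-thione) | C=C[C@](C)(O[Si](C)(C)C(C)(C)C)CCC(=O)On1ccccc1=S | intermediate
18 | (R)-5-iodo-3-methyl-3-(TBS-oxy)pent-1-ene | C=C[C@](C)(O[Si](C)(C)C(C)(C)C)CCI | intermediate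
19 | (R)-3-methyl-3-(TBS-oxy)pent-4-enyllithium | C=C[C@](C)(O[Si](C)(C)C(C)(C)C)CC[Li] | intermediate
20 | C9 tertiary allylic alcohol: 9β-OH, 9α side chain, Δ7, 2α,3α-acetonide, 13-OTBS, 20-OTBS | C=C[C@](C)(O[Si](C)(C)C(C)(C)C)CC[C@]1(O)C(C)=CC[C@H]2C(C)(C)[C@@H]3OC(C)(C)O[C@@H]3C[C@]12CO[Si](C)(C)C(C)(C)C | intermediate
21 | 7-oxo-labda-8,14-diene: 2α,3α-acetonide, 13-OTBS, 20-OTBS | C=C[C@](C)(O[Si](C)(C)C(C)(C)C)CCC1=C(C)C(=O)C[C@H]2C(C)(C)[C@@H]3OC(C)(C)O[C@@H]3C[C@]12CO[Si](C)(C)C(C)(C)C | intermediate
22 | lithium C7 enolate (Δ7, 9α-H) | [Li+].C=C[C@](C)(O[Si](C)(C)C(C)(C)C)CC[C@H]1C(C)=C([O-])C[C@H]2C(C)(C)[C@@H]3OC(C)(C)O[C@@H]3C[C@]12CO[Si](C)(C)C(C)(C)C | intermediate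
23 | Δ7-enol triflate (7-OTf, 9α-H) | C=C[C@](C)(O[Si](C)(C)C(C)(C)C)CC[C@H]1C(C)=C(OS(=O)(=O)C(F)(F)F)C[C@H]2C(C)(C)[C@@H]3OC(C)(C)O[C@@H]3C[C@]12CO[Si](C)(C)C(C)(C)C | intermediate
24 | labda-7,14-diene: 2α,3α-acetonide, 13-OTBS, 20-OTBS | C=C[C@](C)(O[Si](C)(C)C(C)(C)C)CC[C@H]1C(C)=CC[C@H]2C(C)(C)[C@@H]3OC(C)(C)O[C@@H]3C[C@]12CO[Si](C)(C)C(C)(C)C | intermediate
25 | 7α,8α-epoxide of 24 | C=C[C@](C)(O[Si](C)(C)C(C)(C)C)CC[C@H]1[C@]4(C)O[C@@H]4C[C@H]2C(C)(C)[C@@H]3OC(C)(C)O[C@@H]3C[C@]12CO[Si](C)(C)C(C)(C)C | intermediate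
26 | 7α-hydroxy-labda-8(17),14-diene: 2α,3α-acetonide, 13-OTBS, 20-OTBS | C=C[C@](C)(O[Si](C)(C)C(C)(C)C)CC[C@H]1C(=C)[C@H](O)C[C@H]2C(C)(C)[C@@H]3OC(C)(C)O[C@@H]3C[C@]12CO[Si](C)(C)C(C)(C)C | intermediate
27 | 7-O-TBS ether of 26 | C=C[C@](C)(O[Si](C)(C)C(C)(C)C)CC[C@H]1C(=C)[C@H](O[Si](C)(C)C(C)(C)C)C[C@H]2C(C)(C)[C@@H]3OC(C)(C)O[C@@H]3C[C@]12CO[Si](C)(C)C(C)(C)C | intermediate
28 | C20 primary alcohol (7,13-bis-OTBS, 2α,3α-acetonide) | C=C[C@](C)(O[Si](C)(C)C(C)(C)C)CC[C@H]1C(=C)[C@H](O[Si](C)(C)C(C)(C)C)C[C@H]2C(C)(C)[C@@H]3OC(C)(C)O[C@@H]3C[C@]12CO | intermediate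
29 | C20 acetate of 28 | C=C[C@](C)(O[Si](C)(C)C(C)(C)C)CC[C@H]1C(=C)[C@H](O[Si](C)(C)C(C)(C)C)C[C@H]2C(C)(C)[C@@H]3OC(C)(C)O[C@@H]3C[C@]12COC(C)=O | intermediate
30 | 2α,3α-diol (20-OAc, 7,13-bis-OTBS) | C=C[C@](C)(O[Si](C)(C)C(C)(C)C)CC[C@H]1C(=C)[C@H](O[Si](C)(C)C(C)(C)C)C[C@H]2C(C)(C)[C@H](O)[C@H](O)C[C@]12COC(C)=O | intermediate
31 | 2-O-angelate (3α-OH free, 20-OAc, 7,13-bis-OTBS) | C=C[C@](C)(O[Si](C)(C)C(C)(C)C)CC[C@H]1C(=C)[C@H](O[Si](C)(C)C(C)(C)C)C[C@H]2C(C)(C)[C@H](O)[C@H](OC(=O)/C(C)=C\C)C[C@]12COC(C)=O | intermediate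
32 | (13R)-20-acetoxy-2α-angeloyloxy-labda-8(17),14-diene-3α,7α,13-triol | C=C[C@](C)(O)CC[C@H]1C(=C)[C@H](O)C[C@H]2C(C)(C)[C@H](O)[C@H](OC(=O)/C(C)=C\C)C[C@]12COC(C)=O | target

Total step count: 21. Longest linear sequence: 18 steps (steps 1–6 and 10–21, from (R)-carvone); the side-chain branch (steps 7–9) joins at step 10.

Steps most likely to fail

Step 5 (proposed new method). The tertiary C4 radical may be reduced (net hydrogenation of the isopropenyl group) faster than it adds to the weakly activated vinylene carbonate. The intermolecular addition is not expected to show a facial bias, so the adduct radical with the wrong C3 configuration is lost. The C2 radical may also be reduced or diverted to the enone before ring closure. The fallback uses known reactions only, sets out from compound 3 and comes back at compound 11. The enolate of 3 (LiN(i-Pr)2, THF, −78 °C) would be added to acrylonitrile anti to the isopropenyl group to give the cyanoethyl ketone F1. The known HAT-initiated alkene–nitrile cyclisation (Fe(acac)3, PhSiH3, EtOH, 60 °C) would close the C3–C4 bond by 6-exo-dig attack of the C4 radical on the nitrile and give the ring A ketimine F2, which is hydrolysed on work-up to the 4,4-dimethyl-3-ketone F3. Kinetic enolisation toward C2 (KN(SiMe3)2, PhN(SO2CF3)2, THF, −78 °C) would give the Δ2-enol triflate F4, and palladium-catalysed formate reduction (Pd(OAc)2, PPh3, n-Bu3N, HCO2H) the Δ2-ene F5. Dihydroxylation of F5 (OsO4 cat., N-methylmorpholine N-oxide, acetone/H2O) from the α face, opposite the axial C20 and 4β-methyl groups, would then give the 2α,3α-diol 11.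

Step 12. Under dissolving-metal conditions the allylic C13–O bond of the side chain may be cleaved reductively or the enone over-reduced, and O-triflation of the hindered tetrasubstituted enolate may be incomplete. The fallback sets out from compound 21 and comes back at compound 24. Luche reduction (NaBH4, CeCl3·7H2O, MeOH, −78 °C), with hydride delivered from the α face, would give the 7β-allylic alcohol F6. Mitsunobu displacement with 2-nitrobenzenesulfonylhydrazide (PPh3, diethyl azodicarboxylate, N-methylmorpholine, THF, −30 °C) would give with inversion the 7α-sulfonylhydrazine F7. On warming, F7 loses sulfinic acid to the allylic diazene F8, whose retro-ene loss of N2 (Myers reductive 1,3-transposition) delivers hydrogen to C9 from the α face and moves the alkene to C7=C8, giving 24.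

Step 20. The (Z)-2-methylbut-2-enoyl group may isomerise to the (E)-tiglate during activation or acyl transfer, and slow acylation of the hindered glycol may allow acyl migration or double acylation. The fallback sets out from compound 30 and comes back at compound 31. The 2α-hydroxyl would be esterified with 2-[bis(2,2,2-trifluoroethoxy)phosphoryl]propanoic acid (EDC, DMAP cat., CH2Cl2, 0 °C) to give the phosphonopropanoate F9. Still–Gennari olefination of F9 (KN(SiMe3)2, 18-crown-6, THF, −78 °C; acetaldehyde) would then build the (Z)-trisubstituted enoate in place and give 31.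

Further compounds
F1 | step 5 | 10-(2-cyanoethyl)-10-(TBS-oxymethyl)carvone (cyanoethyl trans to isopropenyl) | O=C1C(C)=CC[C@@H](C(C)=C)[C@@]1(CCC#N)CO[Si](C)(C)C(C)(C)C
F2 | step 5 | ring A ketimine (C3=NH, 4,4-dimethyl, trans-decalin, Δ7-9-one, 20-OTBS) | O=C1C(C)=CC[C@H]2C(C)(C)C(=N)CC[C@]12CO[Si](C)(C)C(C)(C)C
F3 | step 5 | 4,4-dimethyl-3-ketone (trans-decalin, Δ7-9-one, 20-OTBS) | O=C1C(C)=CC[C@H]2C(C)(C)C(=O)CC[C@]12CO[Si](C)(C)C(C)(C)C
F4 | step 5 | Δ2-enol triflate of F3 | O=C1C(C)=CC[C@H]2C(C)(C)C(OS(=O)(=O)C(F)(F)F)=CC[C@]12CO[Si](C)(C)C(C)(C)C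
F5 | step 5 | Δ2-ene (4,4-dimethyl, trans-decalin, Δ7-9-one, 20-OTBS) | O=C1C(C)=CC[C@H]2C(C)(C)C=CC[C@]12CO[Si](C)(C)C(C)(C)C
F6 | step 12 | 7β-hydroxy-labda-8,14-diene (2α,3α-acetonide, 13-OTBS, 20-OTBS) | C=C[C@](C)(O[Si](C)(C)C(C)(C)C)CCC1=C(C)[C@@H](O)C[C@H]2C(C)(C)[C@@H]3OC(C)(C)O[C@@H]3C[C@]12CO[Si](C)(C)C(C)(C)C
F7 | step 12 | 7α-[N-(2-nitrobenzenesulfonyl)hydrazino]-labda-8,14-diene derivative | C=C[C@](C)(O[Si](C)(C)C(C)(C)C)CCC1=C(C)[C@H](N(N)S(=O)(=O)c4ccccc4[N+](=O)[O-])C[C@H]2C(C)(C)[C@@H]3OC(C)(C)O[C@@H]3C[C@]12CO[Si](C)(C)C(C)(C)C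
F8 | step 12 | 7α-allylic diazene | C=C[C@](C)(O[Si](C)(C)C(C)(C)C)CCC1=C(C)[C@H](N=N)C[C@H]2C(C)(C)[C@@H]3OC(C)(C)O[C@@H]3C[C@]12CO[Si](C)(C)C(C)(C)C
F9 | step 20 | 2-O-{2-[bis(2,2,2-trifluoroethoxy)phosphoryl]propanoyl} ester of 30 (mixture at the phosphonate-bearing carbon) | C=C[C@](C)(O[Si](C)(C)C(C)(C)C)CC[C@H]1C(=C)[C@H](O[Si](C)(C)C(C)(C)C)C[C@H]2C(C)(C)[C@H](O)[C@H](OC(=O)C(C)P(=O)(OCC(F)(F)F)OCC(F)(F)F)C[C@]12COC(C)=O
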